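**Retrosynthetic overview**
1. Core numbering (6-oxabicyclo[3.2.1]octane): C1 quaternary bridgehead with the dienyl chain, C2 carbinol, C3/C4 methylenes, C5 ether bridgehead with CH(CH3)CHO (its CH is called Cα), O6, C7 (OCH2), C8 (CH with the hydroxypropyl arm).
2. Late stage: the dienyl chain is joined by B-alkyl Suzuki coupling of the C1-CH2CH2 iodide with a dienyl iodide made from cis-α-irone; the C2 methyl carbinol comes from exo addition of MeMgBr to the bicyclic C2 ketone; CHO and the free CH2OH are unveiled last.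
3. Key disconnection, the O6–C7 bond: on the cyclohexane chair C1–C2–C3–C4–C5–C8 the oxygen on C5 and the CH2 on C1 are 1,3-diaxial, so the tetrahydrofuran ring C1–C7–O6–C5–C8 is closed from a C5 tertiary alcohol and an angular C1 methyl group by alkoxy-radical 1,5-hydrogen transfer (hypoiodite reaction).
4. The monocyclic precursor is built on a purchased cyclohexenone: C8 by copper-catalysed asymmetric conjugate addition, C1 by enolate alkylation anti to the C8 arm, C5 and Cα by Z-crotylation of the C5 ketone.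
5. Ring order: carbocycle (bought), then the tetrahydrofuran ring (step 12); the irone ring is bought with both stereocentres in place.

Key step: step 12

Assumption: (1R,5S)-cis-α-irone (28) is used as a single enantiomer (obtained from commercial α-irone by enzymatic resolution if not bought as such). Abbreviations: Bn benzyl, TBS tert-butyldimethylsilyl, TBDPS tert-butyldiphenylsilyl, TES triethylsilyl, Tf trifluoromethanesulfonyl. The SMILES are authoritative for configuration.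

**Step 1**
Reactants: 1 1,4-dioxaspiro[4.5]dec-6-en-8-one
Product: 2 7-iodo-1,4-dioxaspiro[4.5]dec-6-en-8-one
Conditions: I2, pyridine, CH2Cl2, 0 °C → rt
Reagents that add atoms: iodine, II
Why: α-Iodination of a cyclohexenone through pyridine conjugate addition, iodination of the enolate and elimination is a standard reaction that leaves the ketal untouched.

**Step 2**
Reactants: 2 7-iodo-1,4-dioxaspiro[4.5]dec-6-en-8-one
Product: 3 7-methyl-1,4-dioxaspiro[4.5]dec-6-en-8-one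
Conditions: MeB(OH)2, Pd(dppf)Cl2 (5 mol%), K3PO4, dioxane/H2O, 80 °C
Reagents that add atoms: methylboronic acid, CB(O)O
Why: Suzuki–Miyaura coupling of an α-iodoenone places the methyl group (the later C7) regiospecifically on the α-carbon.

**Step 3**
Reactants: 3 7-methyl-1,4-dioxaspiro[4.5]dec-6-en-8-one
Product: 5 {[(6S)-6-(but-3-en-1-yl)-7-methyl-1,4-dioxaspiro[4.5]dec-7-en-8-yl]oxy}trimethylsilane, via zinc enolate 4 (not isolated)
Conditions: (CH2=CHCH2CH2)2Zn, Cu(OTf)2 (3 mol%), (R,S,S)-phosphoramidite from (R)-BINOL and bis[(S)-1-phenylethyl]amine (6 mol%), toluene, −30 → 0 °C; then TMSOTf, Et3N, −30 °C → rt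
Reagents that add atoms: di(but-3-en-1-yl)zinc, C=CCC[Zn]CCC=C; trimethylsilyl trifluoromethanesulfonate, C[Si](C)(C)OS(=O)(=O)C(F)(F)F
Why: Copper-catalysed asymmetric conjugate addition of a dialkylzinc with a phosphoramidite ligand, a reaction type known for 2-methyl- and 4,4-disubstituted cyclohexenones and quinone monoketals, should set C8, the ligand antipode being chosen by analogy with the known sense of addition to cyclohexenone, and O-silylation fixes the regiodefined enolate.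

**Step 4**
Reactants: 6 2-(benzyloxy)ethan-1-ol
Product: 7 2-(benzyloxy)ethyl trifluoromethanesulfonate
Conditions: Tf2O, pyridine, CH2Cl2, −78 → 0 °C (used at once)
Reagents that add atoms: trifluoromethanesulfonic anhydride, O=S(=O)(OS(=O)(=O)C(F)(F)F)C(F)(F)F
Why: O-Sulfonylation of the primary alcohol gives an electrophile reactive enough for a congested enolate, where the corresponding iodide would mainly eliminate.

**Step 5**
Reactants: 5 {[(6S)-6-(but-3-en-1-yl)-7-methyl-1,4-dioxaspiro[4.5]dec-7-en-8-yl]oxy}trimethylsilane; 7 2-(benzyloxy)ethyl trifluoromethanesulfonate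
Product: 9 (6S,7S)-7-[2-(benzyloxy)ethyl]-6-(but-3-en-1-yl)-7-methyl-1,4-dioxaspiro[4.5]decan-8-one, via lithium enolate 8 (not isolated)
Conditions: MeLi, THF, 0 °C; then 7, −78 → −20 °C
Reagents that add atoms: none
Why: MeLi cleaves the silyl enol ether to the lithium enolate without regiochemical scrambling, and SN2 C-alkylation should occur on the face anti to the C8 butenyl group, which lies pseudoaxial to avoid allylic strain with the C1 methyl, so that the methyl group ends cis and the new chain trans to the C8 arm.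

**Step 6**
Reactants: 9 (6S,7S)-7-[2-(benzyloxy)ethyl]-6-(but-3-en-1-yl)-7-methyl-1,4-dioxaspiro[4.5]decan-8-one
Product: 10 methyl 3-[(6S,7S)-7-[2-(benzyloxy)ethyl]-7-methyl-8-oxo-1,4-dioxaspiro[4.5]decan-6-yl]propanoate
Conditions: O3, NaOH (2.5 M in MeOH), CH2Cl2, −78 °C
Reagents that add atoms: ozone, [O-][O+]=O; methanol, CO
Why: Ozonolysis in methanolic NaOH converts a terminal alkene directly into the one-carbon-shorter methyl ester through the methoxy hydroperoxide, while the ketal, the ketone (no epimerisable α-stereocentre) and the benzyl ether survive.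

**Step 7**
Reactants: 10 methyl 3-[(6S,7S)-7-[2-(benzyloxy)ethyl]-7-methyl-8-oxo-1,4-dioxaspiro[4.5]decan-6-yl]propanoate
Product: 11 methyl 3-[(1S,2S)-2-[2-(benzyloxy)ethyl]-2-methyl-3,6-dioxocyclohexyl]propanoate
Conditions: 1 M HCl, THF, rt (stopped at full conversion)
Reagents that add atoms: water, O
Why: Acid-catalysed ketal hydrolysis frees the C5 ketone under conditions mild enough to spare the methyl ester and to limit enolisation toward C8.

**Step 8**
Reactants: 12 (Z)-crotylboronic acid pinacol ester [2-[(2Z)-but-2-en-1-yl]-4,4,5,5-tetramethyl-1,3,2-dioxaborolane]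
Product: 13 potassium [(2Z)-but-2-en-1-yl]trifluoroborate
Conditions: KHF2 (aq.), MeOH, 0 °C → rt
Reagents that add atoms: potassium hydrogen difluoride, F.[F-].[K+]
Why: Exchange of pinacol for fluoride keeps the Z geometry and gives the salt that BF3 can activate for addition to ketones.

**Step 9**
Reactants: 11 methyl 3-[(1S,2S)-2-[2-(benzyloxy)ethyl]-2-methyl-3,6-dioxocyclohexyl]propanoate; 13 potassium [(2Z)-but-2-en-1-yl]trifluoroborate
Product: 14 methyl 3-[(1S,2S,6S)-2-[2-(benzyloxy)ethyl]-6-[(2R)-but-3-en-2-yl]-6-hydroxy-2-methyl-3-oxocyclohexyl]propanoate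
Conditions: BF3·OEt2, CH2Cl2, −78 °C
Reagents that add atoms: none
Why: BF3 converts 13 into the Z-crotyl difluoroborane, which should add through a closed chair (Zimmerman–Traxler) transition state to the C5 carbonyl (C2 is shielded by the quaternary C1) on the face opposite the C8 arm and the C1 methyl group, giving the axial C5 hydroxyl cis to that methyl, with boron on the oxygen lone pair remote from the C8 arm so that the axial Z-methyl group sets Cα (2R in 14, the S centre of the target once vinyl has become CHO).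

**Step 10**
Reactants: 14 methyl 3-[(1S,2S,6S)-2-[2-(benzyloxy)ethyl]-6-[(2R)-but-3-en-2-yl]-6-hydroxy-2-methyl-3-oxocyclohexyl]propanoate
Product: 16 methyl 3-[(1S,2S,6R)-2-[2-(benzyloxy)ethyl]-6-hydroxy-6-[(2R)-1-hydroxypropan-2-yl]-2-methyl-3-oxocyclohexyl]propanoate, via hydroxy aldehyde 15 (not isolated)
Conditions: O3, CH2Cl2, −78 °C; PPh3, −78 °C → rt; then NaBH4, EtOH, −78 → −40 °C
Reagents that add atoms: ozone, [O-][O+]=O
Why: Ozonolysis with reductive work-up cleaves the only alkene, and the β-hydroxy aldehyde is reduced at once at low temperature, where NaBH4 distinguishes an aldehyde from the hindered C2 ketone and the ester, so that Cα is not exposed to epimerisation or retro-aldol cleavage.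

**Step 11**
Reactants: 16 methyl 3-[(1S,2S,6R)-2-[2-(benzyloxy)ethyl]-6-hydroxy-6-[(2R)-1-hydroxypropan-2-yl]-2-methyl-3-oxocyclohexyl]propanoate
Product: 17 methyl 3-[(1S,2S,6R)-2-[2-(benzyloxy)ethyl]-6-[(2R)-1-{[tert-butyl(dimethyl)silyl]oxy}propan-2-yl]-6-hydroxy-2-methyl-3-oxocyclohexyl]propanoate
Conditions: TBSCl, imidazole, CH2Cl2, 0 °C
Reagents that add atoms: tert-butyldimethylsilyl chloride, CC(C)(C)[Si](C)(C)Cl
Why: Silylation is selective for the primary hydroxyl and leaves the tertiary C5 hydroxyl free for the key step.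

**Step 12**
Reactants: 17 methyl 3-[(1S,2S,6R)-2-[2-(benzyloxy)ethyl]-6-[(2R)-1-{[tert-butyl(dimethyl)silyl]oxy}propan-2-yl]-6-hydroxy-2-methyl-3-oxocyclohexyl]propanoate
Product: 20 methyl 3-[(1S,5R,8S)-1-[2-(benzyloxy)ethyl]-5-[(2R)-1-{[tert-butyl(dimethyl)silyl]oxy}propan-2-yl]-2-oxo-6-oxabicyclo[3.2.1]octan-8-yl]propanoate, via hypoiodite 18 (not isolated), via primary iodide 19 (not isolated)
Conditions: PhI(OAc)2 (2.2 equiv), I2 (1.0 equiv), cyclohexane/CH2Cl2, visible light (tungsten lamp), 25–35 °C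
Reagents that add atoms: none
Why: Acetyl hypoiodite formed from PhI(OAc)2 and I2 converts the C5 hydroxyl into hypoiodite 18, light cleaves the O–I bond, the tertiary alkoxy radical takes a hydrogen from the 1,3-diaxial C1 methyl group through a six-membered transition state, iodine traps the primary C7 radical as iodide 19, and the C5 oxygen displaces the iodide once acetyl hypoiodite has oxidised it to a hypervalent leaving group. The closest known reaction type is the hypoiodite etherification of 1,3-diaxial alcohol–methyl pairs, as in steroid 6β-alcohols giving 6,19-ethers and in tertiary terpene carbinols. The tetrahydrofuran ring C1–C7–O6–C5–C8 closes by 5-exo-tet substitution at C7. No stereocentre is created, since C1 and C5 keep their configuration and only the cis-diaxial bridge is geometrically possible. The step needs hydrogen transfer from C7 to beat β-scission of the C5–Cα and C5–C8 bonds and abstraction from the arms: in the chair with the three large groups equatorial the O···H–C7 contact is already in place, the first CH2 of the equatorial benzyloxyethyl chain on C1 points away from the axial oxygen and its OCH2 is reached only through a seven-membered transition state, the CH2 next to the ester is electron-poor toward the electrophilic oxygen radical, and the nonpolar solvent disfavours fragmentation. Iodine capture of the C7 radical, close to diffusion control, should outrun the 1,2-acyl shift (Dowd–Beckwith pathway) open to this β-keto radical.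

**Step 13**
Reactants: 20 methyl 3-[(1S,5R,8S)-1-[2-(benzyloxy)ethyl]-5-[(2R)-1-{[tert-butyl(dimethyl)silyl]oxy}propan-2-yl]-2-oxo-6-oxabicyclo[3.2.1]octan-8-yl]propanoate
Product: 21 3-[(1S,2S,5R,8S)-1-[2-(benzyloxy)ethyl]-5-[(2R)-1-(TBSO)propan-2-yl]-2-hydroxy-6-oxabicyclo[3.2.1]octan-8-yl]propan-1-ol
Conditions: LiAlH4, THF, 0 °C
Reagents that add atoms: none
Why: Hydride reduction converts the ester into the primary alcohol and the C2 ketone (exo attack) into a secondary alcohol whose configuration is immaterial because C2 is reoxidised in step 15, and the silyl and benzyl ethers are inert.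

**Step 14**
Reactants: 21 3-[(1S,2S,5R,8S)-1-[2-(benzyloxy)ethyl]-5-[(2R)-1-(TBSO)propan-2-yl]-2-hydroxy-6-oxabicyclo[3.2.1]octan-8-yl]propan-1-ol
Product: 22 (1S,2S,5R,8S)-1-[2-(benzyloxy)ethyl]-5-[(2R)-1-(TBSO)propan-2-yl]-8-[3-(TBDPSO)propyl]-6-oxabicyclo[3.2.1]octan-2-ol
Conditions: TBDPSCl, imidazole, CH2Cl2, 0 °C
Reagents that add atoms: tert-butyldiphenylsilyl chloride, CC(C)(C)[Si](Cl)(c1ccccc1)c1ccccc1
Why: The bulky silyl chloride reacts with the unhindered primary hydroxyl and not with the C2 hydroxyl flanked by the quaternary bridgehead.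

**Step 15**
Reactants: 22 (1S,2S,5R,8S)-1-[2-(benzyloxy)ethyl]-5-[(2R)-1-(TBSO)propan-2-yl]-8-[3-(TBDPSO)propyl]-6-oxabicyclo[3.2.1]octan-2-ol
Product: 23 (1S,5R,8S)-1-[2-(benzyloxy)ethyl]-5-[(2R)-1-(TBSO)propan-2-yl]-8-[3-(TBDPSO)propyl]-6-oxabicyclo[3.2.1]octan-2-one
Conditions: Dess–Martin periodinane, CH2Cl2, rt
Reagents that add atoms: none
Why: Dess–Martin oxidation of the secondary alcohol restores the C2 ketone under neutral conditions that spare the silyl and benzyl ethers.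

**Step 16**
Reactants: 23 (1S,5R,8S)-1-[2-(benzyloxy)ethyl]-5-[(2R)-1-(TBSO)propan-2-yl]-8-[3-(TBDPSO)propyl]-6-oxabicyclo[3.2.1]octan-2-one
Product: 24 (1S,2S,5R,8S)-1-[2-(benzyloxy)ethyl]-5-[(2R)-1-(TBSO)propan-2-yl]-8-[3-(TBDPSO)propyl]-2-methyl-6-oxabicyclo[3.2.1]octan-2-ol
Conditions: MeMgBr, THF, −78 → 0 °C
Reagents that add atoms: methylmagnesium bromide, C[Mg]Br
Why: Grignard 1,2-addition should take place on the exo face of C2, anti to the O6–C7 bridge and past only the axial hydrogens on C4 and C8, so that the methyl group is axial and the hydroxyl equatorial as in the target.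

**Step 17**
Reactants: 24 (1S,2S,5R,8S)-1-[2-(benzyloxy)ethyl]-5-[(2R)-1-(TBSO)propan-2-yl]-8-[3-(TBDPSO)propyl]-2-methyl-6-oxabicyclo[3.2.1]octan-2-ol
Product: 25 {[(1S,2S,5R,8S)-1-[2-(benzyloxy)ethyl]-5-[(2R)-1-(TBSO)propan-2-yl]-8-[3-(TBDPSO)propyl]-2-methyl-6-oxabicyclo[3.2.1]octan-2-yl]oxy}triethylsilane
Conditions: TESOTf, 2,6-lutidine, CH2Cl2, 0 °C → rt
Reagents that add atoms: triethylsilyl trifluoromethanesulfonate, CC[Si](CC)(CC)OS(=O)(=O)C(F)(F)F
Why: Silyl triflate silylation masks the tertiary hydroxyl, which would otherwise close a tetrahydrofuran onto the activated C1 chain in steps 19 and 22.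

**Step 18**
Reactants: 25 {[(1S,2S,5R,8S)-1-[2-(benzyloxy)ethyl]-5-[(2R)-1-(TBSO)propan-2-yl]-8-[3-(TBDPSO)propyl]-2-methyl-6-oxabicyclo[3.2.1]octan-2-yl]oxy}triethylsilane
Product: 26 2-[(1S,2S,5R,8S)-5-[(2R)-1-(TBSO)propan-2-yl]-8-[3-(TBDPSO)propyl]-2-methyl-2-(TESO)-6-oxabicyclo[3.2.1]octan-1-yl]ethan-1-ol
Conditions: H2 (1 atm), 10% Pd/C, EtOAc, rt
Reagents that add atoms: none
Why: Hydrogenolysis removes the benzyl ether at a stage with no alkene present, and the three silyl ethers are stable in a neutral aprotic solvent.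

**Step 19**
Reactants: 26 2-[(1S,2S,5R,8S)-5-[(2R)-1-(TBSO)propan-2-yl]-8-[3-(TBDPSO)propyl]-2-methyl-2-(TESO)-6-oxabicyclo[3.2.1]octan-1-yl]ethan-1-ol
Product: 27 (1S,2S,5R,8S)-1-(2-iodoethyl)-5-[(2R)-1-(TBSO)propan-2-yl]-8-[3-(TBDPSO)propyl]-2-methyl-2-(TESO)-6-oxabicyclo[3.2.1]octane
Conditions: I2, PPh3, imidazole, CH2Cl2, 0 °C → rt
Reagents that add atoms: iodine, II
Why: Appel-type iodination converts the unhindered primary alcohol into the iodide by SN2 displacement of the alkoxyphosphonium ion.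

**Step 20**
Reactants: 28 (1R,5S)-cis-α-irone [(3E)-4-[(1R,5S)-2,5,6,6-tetramethylcyclohex-2-en-1-yl]but-3-en-2-one]
Product: 30 (1R,5S)-1-[(1E)-but-1-en-3-yn-1-yl]-2,5,6,6-tetramethylcyclohex-2-ene, via enol phosphate 29 (not isolated)
Conditions: LDA, THF, −78 °C; ClP(O)(OEt)2; then LDA (2.3 equiv), −78 °C → rt
Reagents that add atoms: none
Why: Kinetic deprotonation at the acetyl methyl group, O-phosphorylation and base-induced elimination of the enol phosphate turn the methyl ketone into the terminal alkyne, the low temperature being needed to keep the doubly allylic ring C1–H untouched.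

**Step 21**
Reactants: 30 (1R,5S)-1-[(1E)-but-1-en-3-yn-1-yl]-2,5,6,6-tetramethylcyclohex-2-ene
Product: 32 (1R,5S)-1-[(1E,3E)-4-iodo-3-methylbuta-1,3-dien-1-yl]-2,5,6,6-tetramethylcyclohex-2-ene, via alkenylalane 31 (not isolated)
Conditions: AlMe3, Cp2ZrCl2 (0.3 equiv), CH2Cl2, 0 °C → rt; then I2, THF, −30 → 0 °C
Reagents that add atoms: trimethylaluminium, C[Al](C)C; iodine, II
Why: Zirconium-catalysed Negishi carboalumination adds methyl and aluminium syn across the terminal alkyne with methyl on the internal carbon, and iodinolysis with retention gives the E-iodide.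

**Step 22**
Reactants: 27 (1S,2S,5R,8S)-1-(2-iodoethyl)-5-[(2R)-1-(TBSO)propan-2-yl]-8-[3-(TBDPSO)propyl]-2-methyl-2-(TESO)-6-oxabicyclo[3.2.1]octane; 32 (1R,5S)-1-[(1E,3E)-4-iodo-3-methylbuta-1,3-dien-1-yl]-2,5,6,6-tetramethylcyclohex-2-ene
Product: 35 (1S,2S,5R,8S)-5-[(2R)-1-(TBSO)propan-2-yl]-8-[3-(TBDPSO)propyl]-2-methyl-1-{(3E,5E)-4-methyl-6-[(1R,5S)-2,5,6,6-tetramethylcyclohex-2-en-1-yl]hexa-3,5-dien-1-yl}-2-(TESO)-6-oxabicyclo[3.2.1]octane, via alkyllithium 33 (not isolated), via lithium borinate 34 (not isolated)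
Conditions: 27, t-BuLi (2.1 equiv), Et2O, −78 °C; B-methoxy-9-BBN, THF, −78 °C → rt; then 32, Pd(dppf)Cl2 (5 mol%), AsPh3, K3PO4 (3 M aq.), DMF, rt
Reagents that add atoms: none
Why: Lithium–iodine exchange and capture by B-methoxy-9-BBN give the borinate that transfers its primary alkyl group in a B-alkyl Suzuki–Miyaura coupling with the alkenyl iodide, with retention of the E,E-diene geometry.

**Step 23**
Reactants: 35 (1S,2S,5R,8S)-5-[(2R)-1-(TBSO)propan-2-yl]-8-[3-(TBDPSO)propyl]-2-methyl-1-{(3E,5E)-4-methyl-6-[(1R,5S)-2,5,6,6-tetramethylcyclohex-2-en-1-yl]hexa-3,5-dien-1-yl}-2-(TESO)-6-oxabicyclo[3.2.1]octane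
Product: 36 (2R)-2-[(1S,2S,5R,8S)-8-[3-(TBDPSO)propyl]-2-hydroxy-2-methyl-1-{(3E,5E)-4-methyl-6-[(1R,5S)-2,5,6,6-tetramethylcyclohex-2-en-1-yl]hexa-3,5-dien-1-yl}-6-oxabicyclo[3.2.1]octan-5-yl]propan-1-ol
Conditions: CSA (0.2 equiv), MeOH/CH2Cl2, 0 °C
Reagents that add atoms: none
Why: Acid-catalysed methanolysis removes the TES and TBS ethers much faster than the primary TBDPS ether, and the diene and the non-allylic tertiary alcohol tolerate the mild acid.

**Step 24**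
Reactants: 36 (2R)-2-[(1S,2S,5R,8S)-8-[3-(TBDPSO)propyl]-2-hydroxy-2-methyl-1-{(3E,5E)-4-methyl-6-[(1R,5S)-2,5,6,6-tetramethylcyclohex-2-en-1-yl]hexa-3,5-dien-1-yl}-6-oxabicyclo[3.2.1]octan-5-yl]propan-1-ol
Product: 37 (2S)-2-[(1S,2S,5R,8S)-8-[3-(TBDPSO)propyl]-2-hydroxy-2-methyl-1-{(3E,5E)-4-methyl-6-[(1R,5S)-2,5,6,6-tetramethylcyclohex-2-en-1-yl]hexa-3,5-dien-1-yl}-6-oxabicyclo[3.2.1]octan-5-yl]propanal
Conditions: Dess–Martin periodinane, NaHCO3, CH2Cl2, 0 °C
Reagents that add atoms: none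
Why: Buffered Dess–Martin oxidation converts the only primary alcohol into the aldehyde without touching the tertiary alcohol or the diene and without base that could epimerise Cα or eliminate the β-alkoxy group.

**Step 25**
Reactants: 37 (2S)-2-[(1S,2S,5R,8S)-8-[3-(TBDPSO)propyl]-2-hydroxy-2-methyl-1-{(3E,5E)-4-methyl-6-[(1R,5S)-2,5,6,6-tetramethylcyclohex-2-en-1-yl]hexa-3,5-dien-1-yl}-6-oxabicyclo[3.2.1]octan-5-yl]propanal
Product: 38 (2S)-2-[(1S,2S,5R,8S)-2-hydroxy-8-(3-hydroxypropyl)-2-methyl-1-{(3E,5E)-4-methyl-6-[(1R,5S)-2,5,6,6-tetramethylcyclohex-2-en-1-yl]hexa-3,5-dien-1-yl}-6-oxabicyclo[3.2.1]octan-5-yl]propanal (CNP0419303.1)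
Conditions: HF·pyridine, pyridine, THF, 0 °C → rt
Reagents that add atoms: none
Why: Buffered fluoride desilylation frees the primary alcohol under weakly acidic conditions that the β-alkoxy α-methyl aldehyde should tolerate.

**Compound list**
1 | 1,4-dioxaspiro[4.5]dec-6-en-8-one | O=C1C=CC2(CC1)OCCO2 | starting material
2 | 7-iodo-1,4-dioxaspiro[4.5]dec-6-en-8-one | O=C1C(I)=CC2(CC1)OCCO2 | intermediate
3 | 7-methyl-1,4-dioxaspiro[4.5]dec-6-en-8-one | CC1=CC2(CCC1=O)OCCO2 | intermediate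
4 | but-3-en-1-ylzinc (6S)-6-(but-3-en-1-yl)-7-methyl-1,4-dioxaspiro[4.5]dec-7-en-8-olate (zinc enolate) | C=CCC[C@H]1C(C)=C(O[Zn]CCC=C)CCC12OCCO2 | intermediate (not isolated)
5 | {[(6S)-6-(but-3-en-1-yl)-7-methyl-1,4-dioxaspiro[4.5]dec-7-en-8-yl]oxy}trimethylsilane | C=CCC[C@H]1C(C)=C(O[Si](C)(C)C)CCC12OCCO2 | intermediate
6 | 2-(benzyloxy)ethan-1-ol | OCCOCc1ccccc1 | starting material
7 | 2-(benzyloxy)ethyl trifluoromethanesulfonate | O=S(=O)(OCCOCc1ccccc1)C(F)(F)F | intermediate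
8 | lithium (6S)-6-(but-3-en-1-yl)-7-methyl-1,4-dioxaspiro[4.5]dec-7-en-8-olate | C=CCC[C@H]1C(C)=C(O[Li])CCC12OCCO2 | intermediate (not isolated)
9 | (6S,7S)-7-[2-(benzyloxy)ethyl]-6-(but-3-en-1-yl)-7-methyl-1,4-dioxaspiro[4.5]decan-8-one | O(Cc1ccccc1)CC[C@@]1(C)[C@H](CCC=C)C2(OCCO2)CCC1=O | intermediate
10 | methyl 3-[(6S,7S)-7-[2-(benzyloxy)ethyl]-7-methyl-8-oxo-1,4-dioxaspiro[4.5]decan-6-yl]propanoate | O(Cc1ccccc1)CC[C@@]1(C)[C@H](CCC(=O)OC)C2(OCCO2)CCC1=O | intermediate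
11 | methyl 3-[(1S,2S)-2-[2-(benzyloxy)ethyl]-2-methyl-3,6-dioxocyclohexyl]propanoate | O(Cc1ccccc1)CC[C@@]1(C)[C@H](CCC(=O)OC)C(=O)CCC1=O | intermediate
12 | (Z)-crotylboronic acid pinacol ester | C/C=C\CB1OC(C)(C)C(C)(C)O1 | starting material
13 | potassium [(2Z)-but-2-en-1-yl]trifluoroborate | C/C=C\C[B-](F)(F)F.[K+] | intermediate
14 | methyl 3-[(1S,2S,6S)-2-[2-(benzyloxy)ethyl]-6-[(2R)-but-3-en-2-yl]-6-hydroxy-2-methyl-3-oxocyclohexyl]propanoate | O(Cc1ccccc1)CC[C@@]1(C)[C@H](CCC(=O)OC)[C@@](O)([C@H](C)C=C)CCC1=O | intermediate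
15 | methyl 3-[(1S,2S,6R)-2-[2-(benzyloxy)ethyl]-6-hydroxy-2-methyl-3-oxo-6-[(2S)-1-oxopropan-2-yl]cyclohexyl]propanoate | O(Cc1ccccc1)CC[C@@]1(C)[C@H](CCC(=O)OC)[C@@](O)([C@H](C)C=O)CCC1=O | intermediate (not isolated)
16 | methyl 3-[(1S,2S,6R)-2-[2-(benzyloxy)ethyl]-6-hydroxy-6-[(2R)-1-hydroxypropan-2-yl]-2-methyl-3-oxocyclohexyl]propanoate | O(Cc1ccccc1)CC[C@@]1(C)[C@H](CCC(=O)OC)[C@@](O)([C@H](C)CO)CCC1=O | intermediate
17 | methyl 3-[(1S,2S,6R)-2-[2-(benzyloxy)ethyl]-6-[(2R)-1-{[tert-butyl(dimethyl)silyl]oxy}propan-2-yl]-6-hydroxy-2-methyl-3-oxocyclohexyl]propanoate (key-step precursor) | O(Cc1ccccc1)CC[C@@]1(C)[C@H](CCC(=O)OC)[C@@](O)([C@H](C)CO[Si](C)(C)C(C)(C)C)CCC1=O | intermediate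
18 | C5 hypoiodite (O-iodo derivative) of 17 | O(Cc1ccccc1)CC[C@@]1(C)[C@H](CCC(=O)OC)[C@@](OI)([C@H](C)CO[Si](C)(C)C(C)(C)C)CCC1=O | intermediate (not isolated)
19 | methyl 3-[(1S,2R,6R)-2-[2-(benzyloxy)ethyl]-6-[(2R)-1-(TBSO)propan-2-yl]-6-hydroxy-2-(iodomethyl)-3-oxocyclohexyl]propanoate | O(Cc1ccccc1)CC[C@@]1(CI)[C@H](CCC(=O)OC)[C@@](O)([C@H](C)CO[Si](C)(C)C(C)(C)C)CCC1=O | intermediate (not isolated)
20 | methyl 3-[(1S,5R,8S)-1-[2-(benzyloxy)ethyl]-5-[(2R)-1-{[tert-butyl(dimethyl)silyl]oxy}propan-2-yl]-2-oxo-6-oxabicyclo[3.2.1]octan-8-yl]propanoate (key-step product) | O(Cc3ccccc3)CC[C@]12CO[C@]([C@H](C)CO[Si](C)(C)C(C)(C)C)(CCC1=O)[C@H]2CCC(=O)OC | intermediate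
21 | 3-[(1S,2S,5R,8S)-1-[2-(benzyloxy)ethyl]-5-[(2R)-1-(TBSO)propan-2-yl]-2-hydroxy-6-oxabicyclo[3.2.1]octan-8-yl]propan-1-ol | O(Cc3ccccc3)CC[C@]12CO[C@]([C@H](C)CO[Si](C)(C)C(C)(C)C)(CC[C@@H]1O)[C@H]2CCCO | intermediate
22 | (1S,2S,5R,8S)-1-[2-(benzyloxy)ethyl]-5-[(2R)-1-(TBSO)propan-2-yl]-8-[3-(TBDPSO)propyl]-6-oxabicyclo[3.2.1]octan-2-ol | O(Cc3ccccc3)CC[C@]12CO[C@]([C@H](C)CO[Si](C)(C)C(C)(C)C)(CC[C@@H]1O)[C@H]2CCCO[Si](c4ccccc4)(c5ccccc5)C(C)(C)C | intermediate
23 | (1S,5R,8S)-1-[2-(benzyloxy)ethyl]-5-[(2R)-1-(TBSO)propan-2-yl]-8-[3-(TBDPSO)propyl]-6-oxabicyclo[3.2.1]octan-2-one | O(Cc3ccccc3)CC[C@]12CO[C@]([C@H](C)CO[Si](C)(C)C(C)(C)C)(CCC1=O)[C@H]2CCCO[Si](c4ccccc4)(c5ccccc5)C(C)(C)C | intermediate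
24 | (1S,2S,5R,8S)-1-[2-(benzyloxy)ethyl]-5-[(2R)-1-(TBSO)propan-2-yl]-8-[3-(TBDPSO)propyl]-2-methyl-6-oxabicyclo[3.2.1]octan-2-ol | O(Cc3ccccc3)CC[C@]12CO[C@]([C@H](C)CO[Si](C)(C)C(C)(C)C)(CC[C@]1(C)O)[C@H]2CCCO[Si](c4ccccc4)(c5ccccc5)C(C)(C)C | intermediate
25 | 2-O-triethylsilyl ether of 24 | O(Cc3ccccc3)CC[C@]12CO[C@]([C@H](C)CO[Si](C)(C)C(C)(C)C)(CC[C@]1(C)O[Si](CC)(CC)CC)[C@H]2CCCO[Si](c4ccccc4)(c5ccccc5)C(C)(C)C | intermediate
26 | 2-[(1S,2S,5R,8S)-5-[(2R)-1-(TBSO)propan-2-yl]-8-[3-(TBDPSO)propyl]-2-methyl-2-(TESO)-6-oxabicyclo[3.2.1]octan-1-yl]ethan-1-ol | OCC[C@]12CO[C@]([C@H](C)CO[Si](C)(C)C(C)(C)C)(CC[C@]1(C)O[Si](CC)(CC)CC)[C@H]2CCCO[Si](c4ccccc4)(c5ccccc5)C(C)(C)C | intermediate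
27 | (1S,2S,5R,8S)-1-(2-iodoethyl)-5-[(2R)-1-(TBSO)propan-2-yl]-8-[3-(TBDPSO)propyl]-2-methyl-2-(TESO)-6-oxabicyclo[3.2.1]octane | ICC[C@]12CO[C@]([C@H](C)CO[Si](C)(C)C(C)(C)C)(CC[C@]1(C)O[Si](CC)(CC)CC)[C@H]2CCCO[Si](c4ccccc4)(c5ccccc5)C(C)(C)C | intermediate
28 | (1R,5S)-cis-α-irone, (3E)-4-[(1R,5S)-2,5,6,6-tetramethylcyclohex-2-en-1-yl]but-3-en-2-one | CC1=CC[C@H](C)C(C)(C)[C@@H]1/C=C/C(C)=O | starting material
29 | diethyl (3E)-4-[(1R,5S)-2,5,6,6-tetramethylcyclohex-2-en-1-yl]buta-1,3-dien-2-yl phosphate | CC1=CC[C@H](C)C(C)(C)[C@@H]1/C=C/C(=C)OP(=O)(OCC)OCC | intermediate (not isolated)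
30 | (1R,5S)-1-[(1E)-but-1-en-3-yn-1-yl]-2,5,6,6-tetramethylcyclohex-2-ene | CC1=CC[C@H](C)C(C)(C)[C@@H]1/C=C/C#C | intermediate
31 | dimethyl{(1E,3E)-2-methyl-4-[(1R,5S)-2,5,6,6-tetramethylcyclohex-2-en-1-yl]buta-1,3-dien-1-yl}alane | CC1=CC[C@H](C)C(C)(C)[C@@H]1/C=C/C(C)=C/[Al](C)C | intermediate (not isolated)
32 | (1R,5S)-1-[(1E,3E)-4-iodo-3-methylbuta-1,3-dien-1-yl]-2,5,6,6-tetramethylcyclohex-2-ene | CC1=CC[C@H](C)C(C)(C)[C@@H]1/C=C/C(C)=C/I | intermediate
33 | primary alkyllithium from 27 (Li in place of I) | [Li]CC[C@]12CO[C@]([C@H](C)CO[Si](C)(C)C(C)(C)C)(CC[C@]1(C)O[Si](CC)(CC)CC)[C@H]2CCCO[Si](c3ccccc3)(c4ccccc4)C(C)(C)C | intermediate (not isolated)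
34 | lithium B-alkyl-B-methoxy-9-borabicyclo[3.3.1]nonan-9-uide (alkyl = the C1 ethyl chain of 27) | [Li+].CO[B-]5(CC[C@]12CO[C@]([C@H](C)CO[Si](C)(C)C(C)(C)C)(CC[C@]1(C)O[Si](CC)(CC)CC)[C@H]2CCCO[Si](c3ccccc3)(c4ccccc4)C(C)(C)C)C6CCCC5CCC6 | intermediate (not isolated)
35 | (1S,2S,5R,8S)-5-[(2R)-1-(TBSO)propan-2-yl]-8-[3-(TBDPSO)propyl]-2-methyl-1-{(3E,5E)-4-methyl-6-[(1R,5S)-2,5,6,6-tetramethylcyclohex-2-en-1-yl]hexa-3,5-dien-1-yl}-2-(TESO)-6-oxabicyclo[3.2.1]octane | CC1=CC[C@H](C)C(C)(C)[C@@H]1/C=C/C(C)=C/CC[C@]12CO[C@]([C@H](C)CO[Si](C)(C)C(C)(C)C)(CC[C@]1(C)O[Si](CC)(CC)CC)[C@H]2CCCO[Si](c3ccccc3)(c4ccccc4)C(C)(C)C | intermediate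
36 | (2R)-2-[(1S,2S,5R,8S)-8-[3-(TBDPSO)propyl]-2-hydroxy-2-methyl-1-{(3E,5E)-4-methyl-6-[(1R,5S)-2,5,6,6-tetramethylcyclohex-2-en-1-yl]hexa-3,5-dien-1-yl}-6-oxabicyclo[3.2.1]octan-5-yl]propan-1-ol | CC1=CC[C@H](C)C(C)(C)[C@@H]1/C=C/C(C)=C/CC[C@]12CO[C@]([C@H](C)CO)(CC[C@]1(C)O)[C@H]2CCCO[Si](c3ccccc3)(c4ccccc4)C(C)(C)C | intermediate
37 | (2S)-2-[(1S,2S,5R,8S)-8-[3-(TBDPSO)propyl]-2-hydroxy-2-methyl-1-{(3E,5E)-4-methyl-6-[(1R,5S)-2,5,6,6-tetramethylcyclohex-2-en-1-yl]hexa-3,5-dien-1-yl}-6-oxabicyclo[3.2.1]octan-5-yl]propanal | CC1=CC[C@H](C)C(C)(C)[C@@H]1/C=C/C(C)=C/CC[C@]12CO[C@]([C@H](C)C=O)(CC[C@]1(C)O)[C@H]2CCCO[Si](c3ccccc3)(c4ccccc4)C(C)(C)C | intermediate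
38 | (2S)-2-[(1S,2S,5R,8S)-2-hydroxy-8-(3-hydroxypropyl)-2-methyl-1-{(3E,5E)-4-methyl-6-[(1R,5S)-2,5,6,6-tetramethylcyclohex-2-en-1-yl]hexa-3,5-dien-1-yl}-6-oxabicyclo[3.2.1]octan-5-yl]propanal | CC1=CC[C@H](C)C(C)(C)[C@@H]1/C=C/C(C)=C/CC[C@]12CO[C@]([C@H](C)C=O)(CC[C@]1(C)O)[C@H]2CCCO | target

**Step count**
Total: 25 steps. Longest linear sequence: 21 steps (steps 1–3, 5–7, 9–19, 22–25); steps 4, 8, 20 and 21 make the side fragments.

**Steps most likely to fail**

1. Step 12 (key step). The process at risk is β-scission of the tertiary C5 alkoxy radical (cleavage of C5–Cα or C5–C8), or hydrogen abstraction from an arm, running faster than the 1,5-hydrogen transfer from C7. The fallback replaces the oxygen radical by a hydroxyl-directed C–H silylation at the same methyl group. It sets out from 17 and returns at 20. NaBH4 in MeOH at 0 °C should reduce the C2 ketone of 17 by axial attack to the equatorial C2 alcohol F1 and leave the ester untouched. Et2SiH2 with catalytic [Ir(cod)OMe]2 in THF at rt converts the secondary hydroxyl of F1 into the diethylhydrosilyl ether F2 while the hindered tertiary C5 hydroxyl stays free. Iridium-catalysed γ-C–H silylation of F2 in the same flask ([Ir(cod)OMe]2, 3,4,7,8-tetramethyl-1,10-phenanthroline, norbornene, THF, 80–100 °C) then functionalises the C1 methyl group, the only primary γ C–H and gauche to the C2 oxygen, to give the C2–O–SiEt2–C7 oxasilolane F3 as a five-membered cyclic silyl ether. Tamao–Fleming oxidation of F3 (H2O2, KHCO3, THF/MeOH) gives the C2,C5,C7-triol F4 with the C7 hydroxymethyl group in place. TsCl in pyridine sulfonylates the primary C7 hydroxyl of F4 to the C7 tosylate F5 and, on warming, the axial C5 hydroxyl of F5 displaces the sulfonate by 5-exo-tet attack to give the bicyclic ether C2 alcohol F6 of the 6-oxabicyclo[3.2.1]octane series. Dess–Martin oxidation of F6 gives 20.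

2. Step 5. The process at risk is O-alkylation of the enolate or elimination of the triflate in place of C-alkylation at the congested carbon. The fallback brings in the two-carbon chain at the ester oxidation level with a more reactive electrophile. It sets out from 5 and returns at 9. MeLi in THF followed by tert-butyl bromoacetate (−78 → 0 °C) should give, by way of lithium enolate 8, the keto ester F7 in which the acetate arm has entered anti to the butenyl group. LiAlH4 in THF at 0 °C reduces the ester and the ketone of F7 to the diol F8 whose ring carbinol configuration is immaterial. NaH (1 equiv), BnBr and Bu4NI in THF at 0 °C benzylate the primary hydroxyl of F8 to the mono-benzyl ether F9 and leave the hindered secondary hydroxyl free. Dess–Martin oxidation of F9 gives 9.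

3. Step 9. The process at risk is competing addition to the C2 carbonyl, loss of facial control in the flexible 1,4-dione, or enolisation toward C8 before addition. The fallback masks C2 as an alcohol so that crotylation meets a single ketone in a defined chair. It sets out from 10 and returns at 14. NaBH4 in MeOH at 0 °C reduces the ketone of 10 to the hydroxy ketal F10 with the ester untouched. 1 M HCl in THF removes the ketal of F10 to give the hydroxy ketone F11 as the only carbonyl electrophile besides the ester. Crotylation of F11 with 13 and BF3·OEt2 (excess, CH2Cl2, −78 °C) gives the C2,C5-diol F12 through the same closed transition state. Dess–Martin oxidation of the secondary alcohol of F12 gives 14.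

**Further compounds**
F1 | step 12 | methyl 3-[(1S,2S,3S,6R)-2-[2-(benzyloxy)ethyl]-6-[(2R)-1-(TBSO)propan-2-yl]-3,6-dihydroxy-2-methylcyclohexyl]propanoate (C2 alcohol of 17) | O(Cc1ccccc1)CC[C@@]1(C)[C@H](CCC(=O)OC)[C@@](O)([C@H](C)CO[Si](C)(C)C(C)(C)C)CC[C@@H]1O
F2 | step 12 | C2 O-diethylhydrosilyl ether of F1 | O(Cc1ccccc1)CC[C@@]1(C)[C@H](CCC(=O)OC)[C@@](O)([C@H](C)CO[Si](C)(C)C(C)(C)C)CC[C@@H]1O[SiH](CC)CC
F3 | step 12 | C2–O–SiEt2–C7 oxasilolane from F2 | O(Cc3ccccc3)CC[C@]12C[Si](CC)(CC)O[C@H]1CC[C@](O)([C@H](C)CO[Si](C)(C)C(C)(C)C)[C@H]2CCC(=O)OC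
F4 | step 12 | methyl 3-[(1S,2S,3S,6R)-2-[2-(benzyloxy)ethyl]-6-[(2R)-1-(TBSO)propan-2-yl]-3,6-dihydroxy-2-(hydroxymethyl)cyclohexyl]propanoate | O(Cc3ccccc3)CC[C@]1(CO)[C@@H](O)CC[C@](O)([C@H](C)CO[Si](C)(C)C(C)(C)C)[C@H]1CCC(=O)OC
F5 | step 12 | C7 4-methylbenzenesulfonate of F4 | O(Cc3ccccc3)CC[C@]1(COS(=O)(=O)c4ccc(C)cc4)[C@@H](O)CC[C@](O)([C@H](C)CO[Si](C)(C)C(C)(C)C)[C@H]1CCC(=O)OC
F6 | step 12 | methyl 3-[(1S,2S,5R,8S)-1-[2-(benzyloxy)ethyl]-5-[(2R)-1-(TBSO)propan-2-yl]-2-hydroxy-6-oxabicyclo[3.2.1]octan-8-yl]propanoate | O(Cc3ccccc3)CC[C@]12CO[C@]([C@H](C)CO[Si](C)(C)C(C)(C)C)(CC[C@@H]1O)[C@H]2CCC(=O)OC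
F7 | step 5 | tert-butyl 2-[(6S,7S)-6-(but-3-en-1-yl)-7-methyl-8-oxo-1,4-dioxaspiro[4.5]decan-7-yl]acetate | CC(C)(C)OC(=O)C[C@@]1(C)[C@H](CCC=C)C2(OCCO2)CCC1=O
F8 | step 5 | 2-[(6S,7S)-6-(but-3-en-1-yl)-8-hydroxy-7-methyl-1,4-dioxaspiro[4.5]decan-7-yl]ethan-1-ol (expected major C8 epimer drawn) | OCC[C@@]1(C)[C@H](CCC=C)C2(OCCO2)CC[C@@H]1O
F9 | step 5 | (6S,7S)-7-[2-(benzyloxy)ethyl]-6-(but-3-en-1-yl)-7-methyl-1,4-dioxaspiro[4.5]decan-8-ol (expected major C8 epimer drawn) | O(Cc1ccccc1)CC[C@@]1(C)[C@H](CCC=C)C2(OCCO2)CC[C@@H]1O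
F10 | step 9 | methyl 3-[(6S,7S)-7-[2-(benzyloxy)ethyl]-8-hydroxy-7-methyl-1,4-dioxaspiro[4.5]decan-6-yl]propanoate (expected major C8 epimer drawn) | O(Cc1ccccc1)CC[C@@]1(C)[C@H](CCC(=O)OC)C2(OCCO2)CC[C@@H]1O
F11 | step 9 | methyl 3-[(1S,2S)-2-[2-(benzyloxy)ethyl]-3-hydroxy-2-methyl-6-oxocyclohexyl]propanoate | O(Cc1ccccc1)CC[C@@]1(C)[C@H](CCC(=O)OC)C(=O)CC[C@@H]1O
F12 | step 9 | methyl 3-[(1S,2S,6S)-2-[2-(benzyloxy)ethyl]-6-[(2R)-but-3-en-2-yl]-3,6-dihydroxy-2-methylcyclohexyl]propanoate | O(Cc1ccccc1)CC[C@@]1(C)[C@H](CCC(=O)OC)[C@@](O)([C@H](C)C=C)CC[C@@H]1O
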